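- The trap in this flask was to read two runs at different loadings as proof that loading hardly matters, when both stood on the same side of a line that the new flask crosses.

the same everywhere: starting material 20 mM
- cedar: reagent 0.60 equiv; protic impurity 1 mM; run made earlier
- alder: reagent 0.90 equiv; protic impurity 1 mM; run made earlier
- flask: reagent 1.20 equiv; protic impurity 1.00 mM; time 1.0 h

- cedar (time / min: target / %, isomer of the product / %): 5.00: 7.3, 2.6; 10.0: 15.2, 7.3; 15.0: 22.0, 8.9; 30.0: 29.4, 14.1; 60.0: 31.3, 17.8
- alder (time / min: target / %, isomer of the product / %): 5.00: 10.2, 5.0; 10.0: 20.4, 8.8; 15.0: 28.1, 13.3; 30.0: 39.0, 19.5; 60.0: 41.2, 23.3

(readings scatter by 0.5 percentage points)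

- share of target in target plus isomer of the product at 80 s
- share of target in target plus isomer of the product at 10 min
- share of target in target plus isomer of the product at 1.0 h
- which of target and isomer of the product there is more of at 1.0 h

- My yardstick was a charge balance. In the flask at 1.20 equiv, 4.00 mM of reagent stood beyond the starting material charged, and I called this the reagent surplus, with equivalence as its zero.
- The surplus was −8.00 mM in cedar and −2.00 mM in alder, so each held less reagent than starting material, and reagent was the limiting reagent on paper.
- I began with the main step, a side-by-side split into target and isomer of the product, which gives a constant share; the pooled readings at 15.0 min put it near 69.3%.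
- Then I added a slow second process. By 60.0 min the pooled share read 63.8%, down by 5.5 percentage points, and I took that drift to be independent of loading below equivalence.
- Then came the rest. Neither run was charged with reagent in excess, so I could not size any attack of reagent on target. For the flask I kept 69.3% for the early times, treated 63.8% at the end as a ceiling, and expected target to stay ahead.
- The forecast gave 70%, 68.5% and 63.5%, with target ahead, holding that “At 1.2 equiv the rate and conversion are higher, but the selectivity should stay similar”. Where I had a ceiling, it had a value.
- The flask gave 71.4%, 69.4% and 58.5%, with target ahead at 34.9% against 24.8%.

    intermediate ⇌ isomer of the product (K = 2.10, k = 0.0200 /min)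
    reagent + target → over-reaction product (k = 2.00 /M/min)
    intermediate ⇌ target (K = 2.50, k = 0.0510 /min)
    starting material + reagent → intermediate + by-product (k = 32.0 /M/min)
    2 starting material → self-condensation product (k = 1.40 /M/min)
    starting material + protic impurity → quenched substrate (k = 280 /M/min)

- In the flask, the reagent charged exceeded the 18.1 mM of by-product formed by 5.90 mM, more than the surplus of 4.00 mM; the half-life of target by over-reaction alone, with reagent as charged, was 0.24 h, short against 1.0 h, and over-reaction product reached 16.0% at 1.00 h. The neighbour flask charged with 0.480 equiv, at a surplus of −10.4 mM, ended with reagent at 0%, over-reaction product at 0.201% and a share of 64.1%.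

The data were generated by integration on assumed constants; noise was put on by code.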